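The route rests on cutting the C1–C10 bond that the oxirane shares with the ten-membered carbocycle (germacrane numbering; C1 = oxirane CH, C10 = oxirane C–CH3). Because ring carbons C2 and C9 are cis on the oxirane, this bond is the σ-bond of a (Z)-trisubstituted cyclodecene, the strain-favoured geometry. Ring-closing metathesis of an acyclic diene (C1 vinyl, C10 isopropenyl) that already carries the trans-γ-lactone, the α-methylene group, the angelate and all five sp3 stereocentres should therefore forge C1–C10 and the carbocycle in one operation; hydroxyl-directed epoxidation then completes the oxirane. The diene is built linearly by two Brown allylborations, a vanadium-directed epoxidation and an Evans aldol–lactonisation.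

Key step: step 15

Remark: ring atoms carry germacrane numbers (C1 oxirane CH, C3 CHOH, C4 C(OH)CH2OH with C15 = CH2OH, C6 lactone O–CH, C7, C8 angelate carbon, C10 oxirane C–CH3, C11–C13 methylene-lactone carbons); W = {(4R,5S)-4-[(4-methoxybenzyloxy)methyl]-2,2-dimethyl-5-(prop-2-en-1-yl)-1,3-dioxolan-4-yl}methyl; compounds 1, 9, 10, angelic acid, both enantiomers of Ipc2BOMe and the Grignard reagents are assumed to be purchasable.

Step 1
Reactants: 1 4-[(tert-butyldimethylsilyl)oxy]butanal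
Product: 2 4-[(tert-butyldimethylsilyl)oxy]-2-methylidenebutanal
Conditions: 37% aq. HCHO, pyrrolidine (10 mol%), EtCO2H (10 mol%), i-PrOH, 45 °C
Reagents that add atoms: formaldehyde, C=O
Why: Amine-catalysed Mannich condensation and elimination (organocatalytic α-methylenation of an aldehyde) installs the C4=C15 methylene that later becomes the C4 carbinol and its CH2OH arm, with no stereocentre formed.

Step 2
Reactants: 2 4-[(tert-butyldimethylsilyl)oxy]-2-methylidenebutanal
Product: 3 (4S)-1-[(tert-butyldimethylsilyl)oxy]-3-methylidenehept-6-en-4-ol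
Conditions: (−)-Ipc2BOMe, CH2=CHCH2MgBr, Et2O, 0 °C → rt; 2, −78 °C; then NaOH, H2O2, rt
Reagents that add atoms: allylmagnesium bromide, C=CC[Mg]Br, delivered as (−)-B-allyldiisopinocampheylborane, C=CCB([C@@H]1C[C@@H]2C[C@H]([C@H]1C)C2(C)C)[C@@H]1C[C@@H]2C[C@H]([C@H]1C)C2(C)C
Why: Brown allylboration through a chair Zimmerman–Traxler transition state, in which the (+)-α-pinene-derived Ipc groups should direct the allyl group to the Si face of the enal, sets C3 as (S).

Step 3
Reactants: 3 (4S)-1-[(tert-butyldimethylsilyl)oxy]-3-methylidenehept-6-en-4-ol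
Product: 4 (1S)-1-[(2R)-2-{2-[(tert-butyldimethylsilyl)oxy]ethyl}oxiran-2-yl]but-3-en-1-ol
Conditions: VO(acac)2 (2 mol%), t-BuOOH (decane), CH2Cl2, 0 °C → rt
Reagents that add atoms: tert-butyl hydroperoxide, CC(C)(C)OO
Why: Hydroxyl-directed vanadium-catalysed epoxidation should attack only the allylic 1,1-disubstituted alkene (the homoallylic vinyl group reacts far more slowly) and, because A(1,2) strain with the geminal CH2 chain disfavours the threo transition state, give the erythro epoxy alcohol, fixing C4 as (R).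

Step 4
Reactants: 4 (1S)-1-[(2R)-2-{2-[(tert-butyldimethylsilyl)oxy]ethyl}oxiran-2-yl]but-3-en-1-ol
Product: 5 (3R,4S)-1-[(tert-butyldimethylsilyl)oxy]-3-{[(4-methoxybenzyl)oxy]methyl}hept-6-ene-3,4-diol
Conditions: 4-MeOC6H4CH2OH, NaH, DMF, 50 °C
Reagents that add atoms: 4-methoxybenzyl alcohol, COc1ccc(CO)cc1
Why: Alkoxide SN2 opening of the 2,2-disubstituted oxirane at its unhindered CH2 carbon (Williamson-type epoxide opening, expected to outrun Payne migration onto the tertiary carbon) leaves both stereocentres untouched and delivers the C15 oxygen already protected as its PMB ether.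

Step 5
Reactants: 5 (3R,4S)-1-[(tert-butyldimethylsilyl)oxy]-3-{[(4-methoxybenzyl)oxy]methyl}hept-6-ene-3,4-diol
Product: 6 tert-butyl{2-[(4R,5S)-4-{[(4-methoxybenzyl)oxy]methyl}-2,2-dimethyl-5-(prop-2-en-1-yl)-1,3-dioxolan-4-yl]ethoxy}dimethylsilane
Conditions: Me2C(OMe)2, PPTS (cat.), CH2Cl2, rt
Reagents that add atoms: 2,2-dimethoxypropane, COC(C)(C)OC
Why: Acid-catalysed transketalisation ties the secondary C3 and tertiary C4 hydroxyls into a dioxolane that should survive base, oxidants, boron and lithium enolates and metathesis.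

Step 6
Reactants: 6 tert-butyl{2-[(4R,5S)-4-{[(4-methoxybenzyl)oxy]methyl}-2,2-dimethyl-5-(prop-2-en-1-yl)-1,3-dioxolan-4-yl]ethoxy}dimethylsilane
Product: 7 2-[(4R,5S)-4-{[(4-methoxybenzyl)oxy]methyl}-2,2-dimethyl-5-(prop-2-en-1-yl)-1,3-dioxolan-4-yl]ethan-1-ol
Conditions: Bu4NF, THF, 0 °C → rt
Reagents that add atoms: none
Why: Fluoride-induced Si–O cleavage frees only the primary C6 hydroxyl, since the acetonide and the PMB ether are inert to fluoride.

Step 7
Reactants: 7 2-[(4R,5S)-4-{[(4-methoxybenzyl)oxy]methyl}-2,2-dimethyl-5-(prop-2-en-1-yl)-1,3-dioxolan-4-yl]ethan-1-ol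
Product: 8 2-[(4R,5S)-4-{[(4-methoxybenzyl)oxy]methyl}-2,2-dimethyl-5-(prop-2-en-1-yl)-1,3-dioxolan-4-yl]acetaldehyde
Conditions: Dess–Martin periodinane, CH2Cl2, rt
Reagents that add atoms: none
Why: Dess–Martin oxidation gives the C6 aldehyde under non-aqueous, nearly neutral conditions, without β-elimination of the C4 ether oxygen and without touching the alkene or the PMB ether.

Step 8
Reactants: 9 (4S)-4-benzyl-1,3-oxazolidin-2-one; 10 methyl 4-chloro-4-oxobutanoate
Product: 11 methyl 4-[(4S)-4-benzyl-2-oxo-1,3-oxazolidin-3-yl]-4-oxobutanoate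
Conditions: n-BuLi, THF, −78 °C; then 10, −78 → 0 °C
Reagents that add atoms: none
Why: N-Acylation of the lithiated oxazolidinone by the acid chloride gives the succinate imide whose imide α-CH2 becomes C7 and whose ester arm becomes C11–C12.

Step 9
Reactants: 8 2-[(4R,5S)-4-{[(4-methoxybenzyl)oxy]methyl}-2,2-dimethyl-5-(prop-2-en-1-yl)-1,3-dioxolan-4-yl]acetaldehyde; 11 methyl 4-[(4S)-4-benzyl-2-oxo-1,3-oxazolidin-3-yl]-4-oxobutanoate
Product: 14 (4S)-4-benzyl-3-{[(2R,3S)-5-oxo-2-W-oxolan-3-yl]carbonyl}-1,3-oxazolidin-2-one, via boron enolate 12 (not isolated), via syn-aldol hydroxy ester 13 (not isolated)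
Conditions: 11, Bu2BOTf, i-Pr2NEt, CH2Cl2, 0 °C; 8, −78 → 0 °C; pH 7 buffer, MeOH, H2O2; then PPTS (cat.), CH2Cl2, rt
Reagents that add atoms: none
Why: Evans syn-aldol reaction of the (Z)-boron enolate through a Zimmerman–Traxler chair, on the enolate face away from the benzyl group, should set C6 (R) and C7 together, and the new C6 hydroxyl then closes onto the methyl ester (5-exo-trig lactonisation) to give the trans-disubstituted γ-lactone.

Step 10
Reactants: 14 (4S)-4-benzyl-3-{[(2R,3S)-5-oxo-2-W-oxolan-3-yl]carbonyl}-1,3-oxazolidin-2-one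
Product: 15 (2R,3S)-5-oxo-2-W-oxolane-3-carboxylic acid
Conditions: LiOH, H2O2, THF/H2O, 0 °C; Na2SO3; HCl (aq) to pH 3
Reagents that add atoms: hydrogen peroxide, OO (as LiOOH; one oxygen stays in the CO2H group)
Why: Hydroperoxide anion attacks the exocyclic imide carbonyl selectively (the lactone, if opened, recloses on acidification), releasing the auxiliary and the C8 carboxylic acid without epimerising C7.

Step 11
Reactants: 15 (2R,3S)-5-oxo-2-W-oxolane-3-carboxylic acid
Product: 17 (2R,3S)-5-oxo-2-W-oxolane-3-carbaldehyde, via acid chloride 16 (not isolated)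
Conditions: Me2C=C(Cl)NMe2, CH2Cl2, 0 °C → rt; then LiAlH(O-t-Bu)3, THF, −78 °C
Reagents that add atoms: none
Why: Neutral acid chloride formation with the Ghosez chloroenamine followed by partial reduction with the hindered hydride LiAlH(O-t-Bu)3 should stop at the C8 aldehyde at −78 °C and leave the lactone untouched, the sensitive β-acyloxy aldehyde being used crude at once.

Step 12
Reactants: 17 (2R,3S)-5-oxo-2-W-oxolane-3-carbaldehyde
Product: 18 (4R,5R)-4-[(1R)-1-hydroxy-3-methylbut-3-en-1-yl]-5-W-oxolan-2-one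
Conditions: (+)-Ipc2BOMe, CH2=C(CH3)CH2MgCl, Et2O, 0 °C → rt; 17, −78 °C; then HOCH2CH2NH2
Reagents that add atoms: 2-methylallylmagnesium chloride, C=C(C)C[Mg]Cl, delivered as (+)-B-(2-methylallyl)diisopinocampheylborane, C=C(C)CB([C@H]1C[C@H]2C[C@@H]([C@@H]1C)C2(C)C)[C@H]1C[C@H]2C[C@@H]([C@@H]1C)C2(C)C
Why: Reagent-controlled Brown methallylboration through a chair transition state should add the 2-methylallyl group to the Re face of the aldehyde and set C8 as (R), and the non-basic ethanolamine work-up avoids migration of the lactone to the new hydroxyl.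

Step 13
Reactants: 18 (4R,5R)-4-[(1R)-1-hydroxy-3-methylbut-3-en-1-yl]-5-W-oxolan-2-one
Product: 21 (4R,5R)-4-[(1R)-1-hydroxy-3-methylbut-3-en-1-yl]-3-methylidene-5-W-oxolan-2-one, via Mannich base 19 (not isolated), via trimethylammonium iodide 20 (not isolated)
Conditions: LiN(i-Pr)2 (2.3 equiv), THF, −78 °C; [CH2=NMe2]I, −78 °C → rt; then MeI, MeOH, rt; then NaHCO3 (aq)/CH2Cl2
Reagents that add atoms: N,N-dimethylmethyleneiminium iodide (Eschenmoser's salt), C=[N+](C)C.[I-]
Why: The alkoxide/lactone-enolate dianion undergoes a Mannich reaction at C11 and Hofmann-type elimination of the quaternised amine then gives the exocyclic C11=C13 methylene, the C11 stereocentre of the intermediates being destroyed in the elimination.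

Step 14
Reactants: 21 (4R,5R)-4-[(1R)-1-hydroxy-3-methylbut-3-en-1-yl]-3-methylidene-5-W-oxolan-2-one
Product: 22 (1R)-3-methyl-1-[(2R,3R)-4-methylidene-5-oxo-2-W-oxolan-3-yl]but-3-en-1-yl (2Z)-2-methylbut-2-enoate
Conditions: angelic acid, 2,4,6-Cl3C6H2COCl, Et3N, toluene, rt; then 21, 80 °C
Reagents that add atoms: angelic acid, C/C=C(/C)C(=O)O
Why: Yamaguchi-type acylation through the preformed mixed anhydride, run without DMAP, should esterify the C8 hydroxyl with retention at C8 and without Z to E isomerisation of the angeloyl double bond.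

Step 15
Reactants: 22 (1R)-3-methyl-1-[(2R,3R)-4-methylidene-5-oxo-2-W-oxolan-3-yl]but-3-en-1-yl (2Z)-2-methylbut-2-enoate
Product: 23 (1(10)Z,3S,4R,6R,7R,8R)-8-angeloyloxy-3,4-(isopropylidenedioxy)-15-[(4-methoxybenzyl)oxy]germacra-1(10),11(13)-dien-12,6-olide
Conditions: RuCl2(=CH-C6H4-2-O-i-Pr)(H2IMes) (second-generation Hoveyda–Grubbs catalyst, 15 mol%), 1,4-benzoquinone (20 mol%), toluene (1 mM), 80 °C
Reagents that add atoms: none
Why: Ring-closing olefin metathesis by the Chauvin mechanism: the ruthenium alkylidene loads on the monosubstituted C1 vinyl group, adds across the C10 isopropenyl group in a [2+2] step, and the ruthenacyclobutane cycloreverts, releasing ethylene and creating the C1=C10 bond. The closest known reaction type is ring-closing metathesis to eight- to ten-membered carbocycles carrying a trisubstituted (Z)-alkene with N-heterocyclic-carbene ruthenium catalysts. The ten-membered carbocycle is closed in an endocyclic mode, both new sp2 carbons lying in the ring, and emerges trans-fused to the existing γ-lactone. No sp3 stereocentre is formed; the alkene should be Z because C2 and C9 are cis in the less strained cyclodecene and reversible metathesis funnels material towards it, and this geometry maps onto the cis-fused oxirane. The step needs chemoselectivity among four alkenes and ring closure over oligomerisation. The electron-poor, more highly substituted methylene-lactone and angelate alkenes should be inert to the catalyst, while high dilution, loss of ethylene and the turn imposed by the dioxolane and the trans-lactone favour cyclisation.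

Step 16
Reactants: 23 (1(10)Z,3S,4R,6R,7R,8R)-8-angeloyloxy-3,4-(isopropylidenedioxy)-15-[(4-methoxybenzyl)oxy]germacra-1(10),11(13)-dien-12,6-olide
Product: 24 (1(10)Z,3S,4R,6R,7R,8R)-8-angeloyloxy-15-hydroxy-3,4-(isopropylidenedioxy)germacra-1(10),11(13)-dien-12,6-olide
Conditions: DDQ, CH2Cl2/pH 7 buffer (10:1), 0 °C
Reagents that add atoms: none
Why: Oxidation of the electron-rich PMB ether to its oxocarbenium ion and hydrolysis frees the C15 hydroxyl under neutral conditions that should leave the alkenes, the esters and the acetonide alone.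

Step 17
Reactants: 24 (1(10)Z,3S,4R,6R,7R,8R)-8-angeloyloxy-15-hydroxy-3,4-(isopropylidenedioxy)germacra-1(10),11(13)-dien-12,6-olide
Product: 25 (1(10)Z,3S,4R,6R,7R,8R)-8-angeloyloxy-3,4,15-trihydroxygermacra-1(10),11(13)-dien-12,6-olide
Conditions: AcOH/H2O (4:1), 45 °C
Reagents that add atoms: none
Why: Mild acid hydrolysis of the dioxolane releases the C3 and C4 hydroxyls before the acid-labile oxirane exists, the trisubstituted ring alkene being stable to aqueous acetic acid.

Step 18
Reactants: 25 (1(10)Z,3S,4R,6R,7R,8R)-8-angeloyloxy-3,4,15-trihydroxygermacra-1(10),11(13)-dien-12,6-olide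
Product: 26 CNP0307250.1, the (1R,10S)-1,10-epoxide of 25
Conditions: VO(acac)2 (5 mol%), t-BuOOH (decane), 2,6-lutidine, CH2Cl2, 0 °C
Reagents that add atoms: tert-butyl hydroperoxide, CC(C)(C)OO
Why: Vanadium-catalysed epoxidation directed by the homoallylic C3 hydroxyl through a chair-like transition state (C4 equatorial, C9 turned outward) should deliver oxygen only to the electron-rich C1=C10 alkene, on the face that places the oxirane oxygen 1,3-syn to the C3 hydroxyl, giving the (1R,10S) cis-fused oxirane while the electron-poor methylene lactone and angelate do not react.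

Compound list
1 | 4-[(tert-butyldimethylsilyl)oxy]butanal | CC(C)(C)[Si](C)(C)OCCCC=O | starting material
2 | 4-[(tert-butyldimethylsilyl)oxy]-2-methylidenebutanal | CC(C)(C)[Si](C)(C)OCCC(=C)C=O | intermediate
3 | (4S)-1-[(tert-butyldimethylsilyl)oxy]-3-methylidenehept-6-en-4-ol | CC(C)(C)[Si](C)(C)OCCC(=C)[C@@H](O)CC=C | intermediate
4 | (1S)-1-[(2R)-2-{2-[(tert-butyldimethylsilyl)oxy]ethyl}oxiran-2-yl]but-3-en-1-ol | CC(C)(C)[Si](C)(C)OCC[C@@]1(CO1)[C@@H](O)CC=C | intermediate
5 | (3R,4S)-1-[(tert-butyldimethylsilyl)oxy]-3-{[(4-methoxybenzyl)oxy]methyl}hept-6-ene-3,4-diol | CC(C)(C)[Si](C)(C)OCC[C@@](O)(COCc1ccc(OC)cc1)[C@@H](O)CC=C | intermediate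
6 | tert-butyl{2-[(4R,5S)-4-{[(4-methoxybenzyl)oxy]methyl}-2,2-dimethyl-5-(prop-2-en-1-yl)-1,3-dioxolan-4-yl]ethoxy}dimethylsilane | CC(C)(C)[Si](C)(C)OCC[C@@](O1)(COCc2ccc(OC)cc2)[C@@H](OC1(C)C)CC=C | intermediate
7 | 2-[(4R,5S)-4-{[(4-methoxybenzyl)oxy]methyl}-2,2-dimethyl-5-(prop-2-en-1-yl)-1,3-dioxolan-4-yl]ethan-1-ol | OCC[C@@](O1)(COCc2ccc(OC)cc2)[C@@H](OC1(C)C)CC=C | intermediate
8 | 2-[(4R,5S)-4-{[(4-methoxybenzyl)oxy]methyl}-2,2-dimethyl-5-(prop-2-en-1-yl)-1,3-dioxolan-4-yl]acetaldehyde | O=CC[C@@](O1)(COCc2ccc(OC)cc2)[C@@H](OC1(C)C)CC=C | intermediate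
9 | (4S)-4-benzyl-1,3-oxazolidin-2-one | O=C1N[C@@H](Cc2ccccc2)CO1 | starting material
10 | methyl 4-chloro-4-oxobutanoate | COC(=O)CCC(Cl)=O | starting material
11 | methyl 4-[(4S)-4-benzyl-2-oxo-1,3-oxazolidin-3-yl]-4-oxobutanoate | COC(=O)CCC(=O)N1[C@@H](Cc2ccccc2)COC1=O | intermediate
12 | (Z)-dibutylboron enolate of 11 | CCCCB(CCCC)O/C(=C\CC(=O)OC)N1[C@@H](Cc2ccccc2)COC1=O | intermediate (not isolated)
13 | methyl (3S,4R)-3-{[(4S)-4-benzyl-2-oxo-1,3-oxazolidin-3-yl]carbonyl}-4-hydroxy-5-[(4R,5S)-4-{[(4-methoxybenzyl)oxy]methyl}-2,2-dimethyl-5-(prop-2-en-1-yl)-1,3-dioxolan-4-yl]pentanoate | O=C(N1[C@@H](Cc2ccccc2)COC1=O)[C@@H](CC(=O)OC)[C@H](O)C[C@@](O3)(COCc4ccc(OC)cc4)[C@@H](OC3(C)C)CC=C | intermediate (not isolated)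
14 | (4S)-4-benzyl-3-{[(2R,3S)-5-oxo-2-W-oxolan-3-yl]carbonyl}-1,3-oxazolidin-2-one | C1C(=O)O[C@H](C[C@@](O3)(COCc4ccc(OC)cc4)[C@@H](OC3(C)C)CC=C)[C@H]1C(=O)N5[C@@H](Cc6ccccc6)COC5=O | intermediate
15 | (2R,3S)-5-oxo-2-W-oxolane-3-carboxylic acid | C1C(=O)O[C@H](C[C@@](O3)(COCc4ccc(OC)cc4)[C@@H](OC3(C)C)CC=C)[C@H]1C(=O)O | intermediate
16 | (2R,3S)-5-oxo-2-W-oxolane-3-carbonyl chloride | C1C(=O)O[C@H](C[C@@](O3)(COCc4ccc(OC)cc4)[C@@H](OC3(C)C)CC=C)[C@H]1C(Cl)=O | intermediate (not isolated)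
17 | (2R,3S)-5-oxo-2-W-oxolane-3-carbaldehyde | C1C(=O)O[C@H](C[C@@](O3)(COCc4ccc(OC)cc4)[C@@H](OC3(C)C)CC=C)[C@H]1C=O | intermediate
18 | (4R,5R)-4-[(1R)-1-hydroxy-3-methylbut-3-en-1-yl]-5-W-oxolan-2-one | C1C(=O)O[C@H](C[C@@](O3)(COCc4ccc(OC)cc4)[C@@H](OC3(C)C)CC=C)[C@H]1[C@H](O)CC(C)=C | intermediate
19 | 3-[(dimethylamino)methyl] derivative of 18 (both C3 epimers) | CN(C)CC1C(=O)O[C@H](C[C@@](O3)(COCc4ccc(OC)cc4)[C@@H](OC3(C)C)CC=C)[C@H]1[C@H](O)CC(C)=C | intermediate (not isolated)
20 | N-methyl quaternary ammonium iodide of 19 | C[N+](C)(C)CC1C(=O)O[C@H](C[C@@](O3)(COCc4ccc(OC)cc4)[C@@H](OC3(C)C)CC=C)[C@H]1[C@H](O)CC(C)=C.[I-] | intermediate (not isolated)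
21 | (4R,5R)-4-[(1R)-1-hydroxy-3-methylbut-3-en-1-yl]-3-methylidene-5-W-oxolan-2-one | C=C1C(=O)O[C@H](C[C@@](O3)(COCc4ccc(OC)cc4)[C@@H](OC3(C)C)CC=C)[C@H]1[C@H](O)CC(C)=C | intermediate
22 | (1R)-3-methyl-1-[(2R,3R)-4-methylidene-5-oxo-2-W-oxolan-3-yl]but-3-en-1-yl (2Z)-2-methylbut-2-enoate | C=C1C(=O)O[C@H](C[C@@](O3)(COCc4ccc(OC)cc4)[C@@H](OC3(C)C)CC=C)[C@H]1[C@H](OC(=O)/C(C)=C\C)CC(C)=C | intermediate
23 | (1(10)Z,3S,4R,6R,7R,8R)-8-angeloyloxy-3,4-(isopropylidenedioxy)-15-[(4-methoxybenzyl)oxy]germacra-1(10),11(13)-dien-12,6-olide | C=C1C(=O)O[C@@H]2C[C@@](O3)(COCc4ccc(OC)cc4)[C@@H](OC3(C)C)C/C=C(C)\C[C@@H](OC(=O)/C(C)=C\C)[C@@H]12 | intermediate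
24 | (1(10)Z,3S,4R,6R,7R,8R)-8-angeloyloxy-15-hydroxy-3,4-(isopropylidenedioxy)germacra-1(10),11(13)-dien-12,6-olide | C=C1C(=O)O[C@@H]2C[C@@](O3)(CO)[C@@H](OC3(C)C)C/C=C(C)\C[C@@H](OC(=O)/C(C)=C\C)[C@@H]12 | intermediate
25 | (1(10)Z,3S,4R,6R,7R,8R)-8-angeloyloxy-3,4,15-trihydroxygermacra-1(10),11(13)-dien-12,6-olide | C=C1C(=O)O[C@@H]2C[C@@](O)(CO)[C@@H](O)C/C=C(C)\C[C@@H](OC(=O)/C(C)=C\C)[C@@H]12 | intermediate
26 | CNP0307250.1, the (1R,10S)-1,10-epoxide of 25 (8-angeloyloxy-1,10-epoxy-3,4,15-trihydroxygermacr-11(13)-en-12,6-olide, trans-fused lactone, cis-fused oxirane) | C=C1C(=O)O[C@@H]2C[C@@](O)(CO)[C@@H](O)C[C@H]3O[C@@]3(C)C[C@@H](OC(=O)/C(C)=C\C)[C@@H]12 | target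

Total step count: 18. Longest linear sequence: 17 steps (1 to 26 through steps 1–7 and 9–18; step 8 prepares the imide 11).

Steps most likely to fail

1. Step 15 (ring-closing metathesis). The carbene may dimerise the substrate through the vinyl group before it engages the hindered isopropenyl group, and alkene migration or E/Z scrambling may erode the ring closure. The fallback closes the same C1–C10 bond by carbonyl coupling on a substrate that carries no reducible enoate; it sets out from 18 and comes back at 23. The C8 hydroxyl of 18 is silylated (TBSOTf, 2,6-lutidine) to give the tert-butyldimethylsilyl ether F1. Lemieux–Johnson cleavage of both alkenes (OsO4 cat., NaIO4, 2,6-lutidine, dioxane/H2O) should give the C1-aldehyde C10-methyl ketone F2. Intramolecular McMurry coupling with low-valent titanium (TiCl3(DME)1.5, Zn(Cu), DME, reflux, slow addition) should then give the (Z)-cyclodecene lactone F3. Methylenation as in step 13, with one equivalent of base, gives the silylated methylene lactone F4; HF·pyridine frees the C8 alcohol F5; and the acylation of step 14 leads to 23.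

2. Step 18 (directed epoxidation). Oxygen may be delivered to the wrong face of the ring alkene, or the new oxirane may be opened transannularly by the C3 or C4 hydroxyl on the Lewis-acidic metal.

3. Step 13 (methylenation of the hydroxy lactone). The C8 alkoxide may attack the lactone carbonyl (migration of the lactone from O6 to O8), and incomplete dianion formation may stall the Mannich step. The fallback removes the free alkoxide; it sets out from 18 and comes back at 21. TESCl and imidazole in DMF give the triethylsilyl ether F6, which is methylenated through its mono-enolate (LiN(i-Pr)2; Eschenmoser's salt; MeI; NaHCO3) to the silylated methylene lactone F7; HF·pyridine in THF then returns 21.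

Further compounds
F1 | step 15 | tert-butyldimethylsilyl ether of 18 | C1C(=O)O[C@H](C[C@@](O3)(COCc4ccc(OC)cc4)[C@@H](OC3(C)C)CC=C)[C@H]1[C@H](O[Si](C)(C)C(C)(C)C)CC(C)=C
F2 | step 15 | keto aldehyde from cleavage of both alkenes of F1 (C1 aldehyde, C10 methyl ketone) | C1C(=O)O[C@H](C[C@@](O3)(COCc4ccc(OC)cc4)[C@@H](OC3(C)C)CC=O)[C@H]1[C@H](O[Si](C)(C)C(C)(C)C)CC(C)=O
F3 | step 15 | (1(10)Z)-8-[(tert-butyldimethylsilyl)oxy]-3,4-(isopropylidenedioxy)-15-[(4-methoxybenzyl)oxy]germacr-1(10)-en-12,6-olide | C1C(=O)O[C@@H]2C[C@@](O3)(COCc4ccc(OC)cc4)[C@@H](OC3(C)C)C/C=C(C)\C[C@@H](O[Si](C)(C)C(C)(C)C)[C@@H]12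
F4 | step 15 | 11(13)-methylidene derivative of F3 | C=C1C(=O)O[C@@H]2C[C@@](O3)(COCc4ccc(OC)cc4)[C@@H](OC3(C)C)C/C=C(C)\C[C@@H](O[Si](C)(C)C(C)(C)C)[C@@H]12
F5 | step 15 | 8-hydroxy compound from desilylation of F4 | C=C1C(=O)O[C@@H]2C[C@@](O3)(COCc4ccc(OC)cc4)[C@@H](OC3(C)C)C/C=C(C)\C[C@@H](O)[C@@H]12
F6 | step 13 | triethylsilyl ether of 18 | C1C(=O)O[C@H](C[C@@](O3)(COCc4ccc(OC)cc4)[C@@H](OC3(C)C)CC=C)[C@H]1[C@H](O[Si](CC)(CC)CC)CC(C)=C
F7 | step 13 | triethylsilyl ether of 21 | C=C1C(=O)O[C@H](C[C@@](O3)(COCc4ccc(OC)cc4)[C@@H](OC3(C)C)CC=C)[C@H]1[C@H](O[Si](CC)(CC)CC)CC(C)=C
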